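**Plan**
- Retrosynthetic cuts, in order: (a) the CH2–C(sp2) bond between the second side-chain carbon and the first chain alkene (B-alkyl Suzuki–Miyaura); (b) the ring bond between the methyl-bearing alkene carbon and the allylic ring CH that carries the side chain (palladium enolate alkenylation); (c) the bond from the carbinol carbon to the ring CH2 (allylboration).
- Enabling feature: in the cyclohexene, the carbinol CH(OH) and the side-chain-bearing CH flank the CMe2 carbon in a cis-1,3 relationship. The hydroxyl oxygen and the first side-chain carbon can therefore be tied into a temporary γ-lactone (O, carbinol C, CMe2, ring CH, C=O), which makes that ring CH an enolisable lactone α-carbon.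
- Forward order: the lactone ring is made first (steps 1–2) and its allyl arm becomes a (Z)-vinyl iodide (steps 3–4). The cyclohexene is then closed onto the lactone enolate to give a 6-oxabicyclo[3.2.1]octenone (step 5). The lactone bridge is cleaved to hydroxyl plus vinyl (steps 6–7), and the C19 chain from farnesyl bromide (steps 8–9) is joined last (step 10).
- Stereochemistry: the carbinol centre (S) comes from reagent-controlled Brown allylboration. The ring CH (R) is relayed from it through the bridged lactone, which also pins the ring alkene because a bridgehead α-carbon cannot enolise. Chain geometry comes from (2E,6E)-farnesyl bromide, syn-hydrozirconation and stereoretentive coupling.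

Key step: step 5

Assumption: methyl 3,3-dimethylpent-4-enoate, (2E,6E)-farnesyl bromide, (−)-B-allyldiisopinocampheylborane (from (+)-α-pinene) and propyne are taken as commercial.

**Step 1**
Reactants: 1 methyl 3,3-dimethylpent-4-enoate
Product: 2 methyl 3,3-dimethyl-4-oxobutanoate
Conditions: O3, CH2Cl2, −78 °C; then Me2S, −78 °C to rt
Reagents that add atoms: ozone, [O-][O+]=O
Why: Ozonolysis with reductive work-up cleaves the only alkene to the neopentyl aldehyde, and the ester is inert to ozone.

**Step 2**
Reactants: 2 methyl 3,3-dimethyl-4-oxobutanoate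
Product: 4 (5S)-4,4-dimethyl-5-(prop-2-en-1-yl)oxolan-2-one, via hydroxy ester 3 (not isolated)
Conditions: (−)-Ipc2B(allyl), Et2O, −78 °C; then 30% H2O2, aq. NaHCO3, rt; then TsOH·H2O (cat.), CH2Cl2, rt
Reagents that add atoms: (−)-B-allyldiisopinocampheylborane, C=CCB([C@@H]1C[C@@H]2C[C@H]([C@H]1C)C2(C)C)[C@@H]1C[C@@H]2C[C@H]([C@H]1C)C2(C)C
Why: Brown allylboration delivers the allyl group through a chair six-membered transition state whose facial bias is set by the isopinocampheyl groups, which should give the (S)-carbinol as it does for pivalaldehyde-type aldehydes (the ester does not react at −78 °C), and the γ-hydroxy ester then closes to the γ-lactone with help from the gem-dimethyl group.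

**Step 3**
Reactants: 4 (5S)-4,4-dimethyl-5-(prop-2-en-1-yl)oxolan-2-one
Product: 5 2-[(2S)-3,3-dimethyl-5-oxooxolan-2-yl]acetaldehyde
Conditions: O3, CH2Cl2, −78 °C; then Me2S, −78 °C to rt
Reagents that add atoms: ozone, [O-][O+]=O
Why: Ozonolysis of the terminal alkene leaves the lactone and the stereocentre untouched.

**Step 4**
Reactants: 5 2-[(2S)-3,3-dimethyl-5-oxooxolan-2-yl]acetaldehyde
Product: 6 (5S)-5-[(2Z)-3-iodobut-2-en-1-yl]-4,4-dimethyloxolan-2-one
Conditions: EtPPh3I, n-BuLi, THF, rt; I2, −78 °C; NaN(SiMe3)2, −20 °C; then 5, −78 °C to rt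
Reagents that add atoms: ethyltriphenylphosphonium iodide, CC[P+](c1ccccc1)(c1ccccc1)c1ccccc1.[I-]; iodine, [I][I]
Why: The Stork–Zhao-type Wittig iodoolefination with the α-iodoethylidene ylide should place iodine cis to the chain (Z), the geometry the ring closure needs, and the reactive non-stabilised ylide should add at −78 °C before β-elimination of the lactone oxygen can compete.

**Step 5**
Reactants: 6 (5S)-5-[(2Z)-3-iodobut-2-en-1-yl]-4,4-dimethyloxolan-2-one
Product: 8 (1R,5S)-2,8,8-trimethyl-6-oxabicyclo[3.2.1]oct-2-en-7-one, via lithium enolate 7 (not isolated)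
Conditions: LiN(SiMe3)2 (1.15 equiv), toluene, −78 °C; then Pd2(dba)3 (2.5 mol %), P(tBu)3 (10 mol %), −78 °C to rt (50 °C if slow)
Reagents that add atoms: none
Why: LiN(SiMe3)2 converts 6 into lithium enolate 7, zerovalent palladium inserts into the vinyl C–I bond with retention of the Z geometry, the enolate is transferred to palladium through carbon to give a seven-membered palladacycle spanning the two cis 1,3-positions of the lactone, and reductive elimination joins the methyl-bearing vinyl carbon to the lactone α-carbon. The closest known reaction type is the palladium-catalysed intramolecular α-alkenylation of ketone and ester enolates with vinyl halides, which is used to close bridged bicycles. The cyclohexene closes in a 6-exo sense (enolate carbon onto the vinyl carbon, C–I bond exocyclic, the alkene of the iodide ending endocyclic), which completes the 6-oxabicyclo[3.2.1]oct-2-ene skeleton. The new stereocentre, the ring CH between the CMe2 carbon and the methyl-bearing alkene carbon, is controlled by the carbinol stereocentre set in step 2, because across the one-carbon CMe2 bridge the iodobutenyl arm can reach only the enolate face cis to itself. The step needs C- over O-alkenylation, no β-hydride elimination and no migration of the new double bond: the quaternary β-carbon removes all β-hydrogens of the palladium enolate and slows Claisen self-condensation, the Z iodide holds palladium on the tether side, and in 8 the α-hydrogen sits at a bridgehead so that enolisation toward the ring alkene is forbidden by Bredt's rule.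

**Step 6**
Reactants: 8 (1R,5S)-2,8,8-trimethyl-6-oxabicyclo[3.2.1]oct-2-en-7-one
Product: 9 (1R,5S)-2,8,8-trimethyl-6-oxabicyclo[3.2.1]oct-2-en-7-ol (lactol; hemiacetal carbon as a mixture of epimers)
Conditions: iBu2AlH (1.1 equiv), CH2Cl2, −78 °C; aq. Rochelle salt
Reagents that add atoms: none
Why: One hydride equivalent at −78 °C should stop at the lactol because the tetrahedral aluminium alkoxide is stable until work-up, and the ring alkene is inert.

**Step 7**
Reactants: 9 (1R,5S)-2,8,8-trimethyl-6-oxabicyclo[3.2.1]oct-2-en-7-ol
Product: 11 (1S,5R)-5-ethenyl-4,6,6-trimethylcyclohex-3-en-1-ol, via hydroxy aldehyde 10 (not isolated)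
Conditions: Ph3PCH3Br (3.3 equiv), KOtBu (3.0 equiv), THF, 0 °C; then 9, 0 °C to rt
Reagents that add atoms: methyltriphenylphosphonium bromide, C[P+](c1ccccc1)(c1ccccc1)c1ccccc1.[Br-]
Why: Wittig methylenation traps the ring-opened hydroxy aldehyde 10 (present as its alkoxide) that equilibrates with the lactolate, and keeping the phosphonium salt in slight excess over the base should leave no free alkoxide base to epimerise the α-carbon or move the ring double bond.

**Step 8**
Reactants: 12 (2E,6E)-farnesyl bromide
Product: 14 (6E,10E)-7,11,15-trimethylhexadeca-6,10,14-trien-2-yne, via lithium acetylide 13 (not isolated)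
Conditions: propyne, n-BuLi (2 equiv per propyne), TMEDA, Et2O–hexane, −78 to 0 °C; then 12, −78 °C to rt; then MeI, 0 °C to rt
Reagents that add atoms: propyne, CC#C; iodomethane, IC
Why: Propargylation of the allylic bromide with 1,3-dilithiopropyne should occur at the more nucleophilic sp3 carbanion by direct SN2 substitution with retention of the E,E geometry, and the remaining lithium acetylide is C-methylated in the same flask.

**Step 9**
Reactants: 14 (6E,10E)-7,11,15-trimethylhexadeca-6,10,14-trien-2-yne
Product: 16 (2E,6E,10E)-2-iodo-7,11,15-trimethylhexadeca-2,6,10,14-tetraene, via alkenylzirconocene chloride 15 (not isolated)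
Conditions: Cp2Zr(H)Cl (2.0 equiv), THF, 50 °C; then I2, THF, −20 °C; aq. Na2S2O3/NaHCO3
Reagents that add atoms: iodine, [I][I]
Why: Hydrozirconation with excess Cp2Zr(H)Cl under equilibrating conditions should place zirconium on the less hindered, methyl-bearing alkyne carbon by syn addition, iodinolysis proceeds with retention to the (E)-2-iodo-2-alkene, and the trisubstituted alkenes are not hydrozirconated.

**Step 10**
Reactants: 11 (1S,5R)-5-ethenyl-4,6,6-trimethylcyclohex-3-en-1-ol; 16 (2E,6E,10E)-2-iodo-7,11,15-trimethylhexadeca-2,6,10,14-tetraene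
Product: 18 camelliol C, via bis-boryl intermediate 17 (not isolated)
Conditions: 9-BBN (2.5 equiv), THF, 0 °C to rt; then 3 M aq. Cs2CO3; then 16, Pd(dppf)Cl2 (5 mol %), AsPh3 (5 mol %), DMF, rt
Reagents that add atoms: none
Why: 9-BBN should hydroborate only the monosubstituted vinyl group at its terminal carbon while the hydroxyl is carried as its borinate, the excess borane is destroyed by the aqueous base before the polyene iodide is added, and the B-alkyl Suzuki–Miyaura coupling joins sp3 to sp2 carbon with retention of the E geometry, the hydroxyl being freed on aqueous work-up.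

**Compound list**
1 | methyl 3,3-dimethylpent-4-enoate | C=CC(C)(C)CC(=O)OC | starting material
2 | methyl 3,3-dimethyl-4-oxobutanoate | O=CC(C)(C)CC(=O)OC | intermediate
3 | methyl (4S)-4-hydroxy-3,3-dimethylhept-6-enoate | C=CC[C@H](O)C(C)(C)CC(=O)OC | intermediate
4 | (5S)-4,4-dimethyl-5-(prop-2-en-1-yl)oxolan-2-one | C=CC[C@@H]1OC(=O)CC1(C)C | intermediate
5 | 2-[(2S)-3,3-dimethyl-5-oxooxolan-2-yl]acetaldehyde | O=CC[C@@H]1OC(=O)CC1(C)C | intermediate
6 | (5S)-5-[(2Z)-3-iodobut-2-en-1-yl]-4,4-dimethyloxolan-2-one | C/C(I)=C/C[C@@H]1OC(=O)CC1(C)C | intermediate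
7 | lithium (5S)-5-[(2Z)-3-iodobut-2-en-1-yl]-4,4-dimethyl-4,5-dihydrofuran-2-olate (lithium enolate of 6) | C/C(I)=C/C[C@@H]1OC(O[Li])=CC1(C)C | intermediate
8 | (1R,5S)-2,8,8-trimethyl-6-oxabicyclo[3.2.1]oct-2-en-7-one | O=C1O[C@H]2CC=C(C)[C@@H]1C2(C)C | intermediate
9 | (1R,5S)-2,8,8-trimethyl-6-oxabicyclo[3.2.1]oct-2-en-7-ol (lactol, epimers at the hemiacetal carbon) | OC1O[C@H]2CC=C(C)[C@@H]1C2(C)C | intermediate
10 | (1R,5S)-5-hydroxy-2,6,6-trimethylcyclohex-2-ene-1-carbaldehyde (open form of 9, present as its alkoxide) | O=C[C@@H]1C(C)=CC[C@H](O)C1(C)C | intermediate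
11 | (1S,5R)-5-ethenyl-4,6,6-trimethylcyclohex-3-en-1-ol | C=C[C@@H]1C(C)=CC[C@H](O)C1(C)C | intermediate
12 | (2E,6E)-1-bromo-3,7,11-trimethyldodeca-2,6,10-triene (farnesyl bromide) | CC(C)=CCC/C(C)=C/CC/C(C)=C/CBr | starting material
13 | lithium (5E,9E)-6,10,14-trimethylpentadeca-5,9,13-trien-1-yn-1-ide | CC(C)=CCC/C(C)=C/CC/C(C)=C/CCC#C[Li] | intermediate
14 | (6E,10E)-7,11,15-trimethylhexadeca-6,10,14-trien-2-yne | CC(C)=CCC/C(C)=C/CC/C(C)=C/CCC#CC | intermediate
15 | chlorobis(cyclopentadienyl)[(2E,6E,10E)-7,11,15-trimethylhexadeca-2,6,10,14-tetraen-2-yl]zirconium | CC(C)=CCC/C(C)=C/CC/C(C)=C/CC/C=C(\C)[Zr](Cl)(C1C=CC=C1)C1C=CC=C1 | intermediate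
16 | (2E,6E,10E)-2-iodo-7,11,15-trimethylhexadeca-2,6,10,14-tetraene | CC(C)=CCC/C(C)=C/CC/C(C)=C/CC/C=C(\C)I | intermediate
17 | 9-{2-[(1R,5S)-5-(9-borabicyclo[3.3.1]nonan-9-yloxy)-2,6,6-trimethylcyclohex-2-en-1-yl]ethyl}-9-borabicyclo[3.3.1]nonane | B3(C4CCCC3CCC4)CC[C@@H]1C(C)=CC[C@H](OB2C5CCCC2CCC5)C1(C)C | intermediate
18 | camelliol C, (1S,5R)-4,6,6-trimethyl-5-[(3E,7E,11E)-3,8,12,16-tetramethylheptadeca-3,7,11,15-tetraen-1-yl]cyclohex-3-en-1-ol | CC(C)=CCC/C(C)=C/CC/C(C)=C/CC/C=C(\C)CC[C@@H]1C(C)=CC[C@H](O)C1(C)C | target

**Step count and risks**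
Total steps: 10. Longest linear sequence: 8 (steps 1–7, then step 10); the chain branch is steps 8–9.

Steps most likely to fail:

Step 5. Reductive elimination at the hindered lactone α-carbon, next to the quaternary carbon and within a bridged palladacycle, may be slow, so that protodeiodination or base-induced dehydroiodination of the vinyl iodide takes over. The fallback sets out from 6 and forms the same bond without a strong base in the coupling event. The lactone is brominated at its α-carbon through the silyl ketene acetal (LiN(SiMe3)2, Me3SiCl, THF, −78 °C; then NBS) to give (5S)-3-bromo-5-[(2Z)-3-iodobut-2-en-1-yl]-4,4-dimethyloxolan-2-one F1 as a mixture of epimers. This is closed by a nickel-catalysed intramolecular reductive cross-electrophile coupling of the α-bromo ester with the vinyl iodide (NiBr2(dme), 4,4'-di-tert-butyl-2,2'-bipyridine, Mn powder, DMF, rt to 40 °C). The α-carbonyl radical is captured by the vinylnickel species, and the bridge again allows only the cis product, so the fallback comes back to the route at 8.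

Step 7. The transient α-branched, β,γ-unsaturated aldehyde may epimerise at the ring CH, or its ring double bond may move into conjugation, under the basic ylide conditions before olefination is complete. The fallback sets out from 9 and splits the olefination into a low-basicity addition and a separate elimination (Peterson olefination). Me3SiCH2Li/CeCl3 in THF at −78 °C adds to the open form to give (1S,5R)-5-[1-hydroxy-2-(trimethylsilyl)ethyl]-4,6,6-trimethylcyclohex-3-en-1-ol F2 as a mixture of carbinol epimers. KH in THF then effects syn-elimination of the β-hydroxysilane to the vinyl group, and the fallback comes back at 11.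

Step 9. Zirconium may be placed in part on the inner alkyne carbon, giving a regioisomeric vinyl iodide that would carry through the coupling as a hard-to-separate branched isomer. The fallback sets out from 12 and lets silicon fix the regiochemistry. Alkylation of 12 with lithiated 1-(trimethylsilyl)propyne (n-BuLi, THF, −78 °C) gives trimethyl[(5E,9E)-6,10,14-trimethylpentadeca-5,9,13-trien-1-yn-1-yl]silane F3. Hydroalumination with iBu2AlH in heptane (aluminium on the silyl-bearing carbon, net trans addition), then MeLi and MeI, gives trimethyl[(2E,6E,10E)-7,11,15-trimethylhexadeca-2,6,10,14-tetraen-2-yl]silane F4. Iododesilylation with NIS at 0 °C, with retention, comes back to the route at 16.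

**Further compounds**
F1 | step 5 | (5S)-3-bromo-5-[(2Z)-3-iodobut-2-en-1-yl]-4,4-dimethyloxolan-2-one | C/C(I)=C/C[C@@H]1OC(=O)C(Br)C1(C)C
F2 | step 7 | (1S,5R)-5-[1-hydroxy-2-(trimethylsilyl)ethyl]-4,6,6-trimethylcyclohex-3-en-1-ol | C[Si](C)(C)CC(O)[C@@H]1C(C)=CC[C@H](O)C1(C)C
F3 | step 9 | trimethyl[(5E,9E)-6,10,14-trimethylpentadeca-5,9,13-trien-1-yn-1-yl]silane | CC(C)=CCC/C(C)=C/CC/C(C)=C/CCC#C[Si](C)(C)C
F4 | step 9 | trimethyl[(2E,6E,10E)-7,11,15-trimethylhexadeca-2,6,10,14-tetraen-2-yl]silane | CC(C)=CCC/C(C)=C/CC/C(C)=C/CC/C=C(\C)[Si](C)(C)C
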